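The numbers in the tables were generated by integration with made-up constants; scatter was added.

A factor of 2.90 separates the two earlier runs, and I carry it through this flask as the charge penalty: the fractional rate constant at a small charge of starting material, divided by the same constant at a large charge, where that constant is the logarithm of the charge over the part not yet product, per unit time.

| flask | starting material | partner | initiator | remark | time |
|---|---|---|---|---|---|
| Saturday's | 6 mM | 42 mM | 0.46 mM | run made earlier |  |
| Monday's | 49 mM | 42 mM | 0.46 mM | run made earlier |  |
| dusk | 5.0 mM | 42.0 mM | 0.46 mM |  | 25 min |
| winter | 10 mM | 42.0 mM | 0.46 mM |  | 25 min |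
| summer | 20 mM | 42.0 mM | 0.46 mM |  | 25 min |
| midnight | 40 mM | 42.0 mM | 0.46 mM |  | 25 min |

| run | time / min | product / % | starting material / % |
|---|---|---|---|
| Saturday's | 4.00 | 20 | 79 |
| Saturday's | 8.00 | 41 | 64 |
| Saturday's | 12.0 | 52 | 45 |
| Saturday's | 20.0 | 75 | 31 |
| Monday's | 4.00 | 4 | 92 |
| Monday's | 8.00 | 19 | 83 |
| Monday's | 12.0 | 27 | 74 |
| Monday's | 20.0 | 38 | 63 |

(scatter of a reading: 2 percentage points)

- "hardly changes" means that all values lie within two and a half points (for a concentration: within two and a half percent of the largest)

- amount of product at the end, in percent of the starting material charged for dusk, winter, summer, midnight, in this order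
- how the row runs (rises all the way / falls, then rises / rises, then falls / hardly changes / falls all the way)

The bench rule says that with partner in excess the reaction is pseudo-first-order, so that every charge reaches the same percent at the same time, and the zero of my scale is therefore a penalty of one. The readings at 20.0 min give a constant of 0.0693 min⁻¹ for Saturday's flask and 0.0239 min⁻¹ for Monday's, so the rule fails between them. Its border is a ratio of starting material to partner of one, where partner stops being in excess: the ratio stands at 0.143 on Saturday, inside the border, and at 1.17 on Monday, past it. But if each product costs one partner, [partner] in Monday's flask has fallen by a factor of 1.80 at that reading, which is less than the penalty, so I expect something the readings don't name to carry the rest. Putting Saturday's constant on dusk and Monday's on midnight, my own reckoning gives about 82.3% and 45.0% at 25 min, with the row falling between them.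

The forecast gives 79%, 73%, 64% and 49%, a narrower span than my two ends, and says “Percent yield should fall steadily”, so its shape is "falls all the way".

The flask gives 79.4%, 76.4%, 69.3% and 51.0%, and the row falls all the way.

    initiator → 2 initiating radical (k = 0.00440 min⁻¹)
    starting material + initiating radical → capped initiator + first chain carrier (k = 2.50 × 10⁶ L mol⁻¹ s⁻¹)
    partner + first chain carrier → product + second chain carrier (k = 57000 L mol⁻¹ s⁻¹)
    starting material + second chain carrier → by-product + first chain carrier (k = 87000 L mol⁻¹ s⁻¹)
    first chain carrier → ended carrier (k = 400 min⁻¹)
    2 second chain carrier → ended chains (k = 2.00 × 10⁸ L mol⁻¹ s⁻¹)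

From dusk to midnight the penalty is 2.21, beside the 2.90 read from the earlier runs. In the same two flasks with the turning of first chain carrier into ended carrier struck out, product reaches 81.7% at dusk and 80.9% at midnight, a penalty of 1.03, which lies close to the zero of the scale. So this ending step is a reason for the fall along the row: the drop of 28 percentage points from dusk to midnight shrinks to 0.82 points without it.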